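You are asked about late times: 14 min in the maple run, while the readings stop at 4.5 min. Maple has the charge of the elm run, so elm's readings serve for it.

| flask | substrate | reagent | free catalyst | time |
|---|---|---|---|---|
| elm | 0.500 M | 1.00 M | 0.00100 M |  |
| larch | 0.500 M | 1.00 M | 0.00200 M |  |
| oak | 0.500 M | 2.00 M | 0.00100 M |  |
| alder | 1.50 M | 1.00 M | 0.00100 M |  |
| maple | 0.500 M | 1.00 M | 0.00100 M | 14 min |

- elm run (time / min: [substrate] / M): 0.18: 0.4803; 0.29: 0.4721; 0.45: 0.4631; 0.72: 0.4372; 1.1: 0.4196; 1.8: 0.3872; 2.8: 0.3518; 4.5: 0.3031
- larch run (time / min: [substrate] / M): 0.18: 0.4653; 0.29: 0.4526; 0.45: 0.4341; 0.72: 0.4058; 1.1: 0.3721; 1.8: 0.3290; 2.8: 0.2818; 4.5: 0.2232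
- oak run (time / min: [substrate] / M): 0.18: 0.4785; 0.29: 0.4672; 0.45: 0.4566; 0.72: 0.4347; 1.1: 0.4146; 1.8: 0.3768; 2.8: 0.3418; 4.5: 0.2964
- alder run (time / min: [substrate] / M): 0.18: 1.4803; 0.29: 1.4670; 0.45: 1.4472; 0.72: 1.4227; 1.1: 1.3881; 1.8: 1.3365; 2.8: 1.2753; 4.5: 1.1851

(each reading ± 0.002 M)

- order of the initial rate in [substrate], near the charge of the elm run, the rate being that where two percent of its substrate are target (one fixed amount of target, the same in the runs compared)
- order of the initial rate in [reagent], near the charge of the elm run, the rate being that where two percent of its substrate are target
- substrate in the maple run at 14 min, as a share of the substrate charged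

- Overall: substrate + reagent -> target, with free catalyst as catalyst.
- Constant volume, constant temperature.
- The analysis sees a species whether free or bound.
- An order is taken over about fifteen percent of the charge, up and down.

My own reckoning builds the rate one process at a time and follows the share of substrate left in maple.

1. Main step only. Take the rate as first order in [substrate]. Elm's first reading gives a constant of 0.223 min⁻¹, which leaves 4.41% at 14 min. The same constant leaves 36.7% in elm at 4.5 min, but the reading there is higher, 60.6%. The flask slows as it goes.

2. Add product inhibition. Take the binding of target to free catalyst as fast and at equilibrium, and reckon with the free catalyst it leaves. Since [target] is the charge minus [substrate], the reciprocal of the rate becomes τ/[substrate] + b, with τ and b constants for one charge. Both τ and b scale inversely with catalyst. Elm's reading at 4.5 min fits this, lying between larch's readings at 1.8 min and 2.8 min, so larch at 4.5 min stands for elm at 9.00 min.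

Integrated, time = τ·ln([substrate] at the start/[substrate]) + b·[target]. The last readings of elm and larch then give τ = 26.0 min, and b times the charge, a time, = −21.6 min, both read from scattered readings. This τ is the late clock: the pseudo-first-order lifetime of substrate as [target] approaches the charge. Were the late clock running from the start, 58.4% would remain at 14 min.

3. The rest. I fold the remaining processes, the reagent's part among them, into τ and b, which were read at 1.00 M of reagent, the charge of maple. Elm's early lifetime of 4.48 min is shorter than the late clock, and b, negative here, carries that head start. A share of 33.3% is reached at 14.1 min, a little after 14 min. One correction along the slope gives 33.6%. I reckon no orders this way.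

The forecast gives 34% (31% to 37.5%), more than my 33.6%, with 0.33 as the order in [substrate] and 0.19 as the order in [reagent]. Its ground for the slowing: “the target inhibits strongly”.

The simulation gives 33.3%, with orders 0.56 and 0.33, both above the forecast's ranges.

    free catalyst + substrate → catalyst-substrate complex (332.4 M⁻¹ min⁻¹)
    catalyst-substrate complex + reagent → target + free catalyst (475.2 M⁻¹ min⁻¹)
    catalyst-substrate complex + substrate ⇌ doubly bound catalyst, settled at all times (1.250 M⁻¹)
    free catalyst + target ⇌ catalyst-product complex, settled at all times (14.60 M⁻¹)

Maple holds 33.3% of its substrate at 14 min, inside the forecast's range. Leaving out the binding into doubly bound catalyst changes that share little. Put that share into the line with the late clock 26.0 min and it returns 14.2 min for maple. In the larch run, with twice the catalyst, τ and b are each taken at half their elm values, so the target should reach a quarter of the charge by 1.04 min; the simulation has 1.06 min.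

The runs stem from a simulated flask with constants of no real substance; noise was put on by code.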